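**Plan**

1. Retrosynthesis: the C2 angelate, the C13 silyl ether and the C7 hydroxyl go first; then ring bonds C4–C5 (ring A) and C9–C10 (ring B) are cut together; the open chain is cut at C5=C10 (olefination), C1–C10 and C6–C7 (alkylations).
2. Forward: (R)-linalool supplies C7–C9 and C11–C17 (its E-methyl becomes C7, the other methyl C17) and is extended by C6/C5 to aldehyde 7. A Z-selective Horner–Wadsworth–Emmons reaction with epoxy phosphonate 11 adds C1–C4, C10 and C20 (as the ester carbon); reduction and acetylation give epoxy triene 14.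
3. A titanocene(III) radical cascade on 14 closes ring A, then ring B, and ends as the 8(17)-alkene. Ring A is then adjusted (C3 ketone, C2 hydroxylation, C3 reduction), O2 is angeloylated, C7 is hydroxylated and the silyl ether is removed.
4. Feature used: C4 (epoxide carbon), the C5=C10 alkene that already carries C20 as CH2OAc, and the C8=C9 alkene that carries C17 as a methyl group stand in a 1,5,9 relationship. Two 6-endo closures therefore give the trans-fused rings A/B with the oxidised angular carbon in place, and a C17 hydrogen ends the cascade.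
5. Stereochemistry: C13 from (R)-linalool; C3 from a Shi epoxidation, passed on to C5, C10 and C9 in the cascade; C2 from α-face Rubottom oxidation; C3 reset by equatorial hydride delivery; C7 from an α-face ene/[2,3] sequence; the Z ester from angelic acid.

Key step: step 10

Assumption: the SMILES is read as (13R)-20-acetoxy-2α-angeloyloxy-labda-8(17),14-diene-3α,7α,13-triol of the normal labdane series (H-5 α, C20 β, side chain at C9 β); labdane numbering and α/β descriptors are used for the ring compounds, and (R)-(−)-linalool of high enantiomeric purity and the L-fructose-derived Shi ketone are taken as purchasable.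

**Route**

Step 1
Reactants: 1 (R)-(−)-linalool
Product: 2 triethyl{[(3R)-3,7-dimethylocta-1,6-dien-3-yl]oxy}silane
Conditions: TESCl, imidazole, DMAP (cat.), DMF, 40 °C
Reagents that add atoms: chlorotriethylsilane, CC[Si](Cl)(CC)CC
Why: Silyl ether formation masks the tertiary allylic alcohol so that the later allylic bromide cannot be closed onto by O13 in an SN2′ sense; the C13 centre is not touched.

Step 2
Reactants: 2 triethyl{[(3R)-3,7-dimethylocta-1,6-dien-3-yl]oxy}silane
Product: 3 (2E,6R)-2,6-dimethyl-6-[(triethylsilyl)oxy]octa-2,7-dien-1-ol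
Conditions: SeO2 (cat.), t-BuOOH, salicylic acid (cat.), CH2Cl2, rt
Reagents that add atoms: tert-butyl hydroperoxide, CC(C)(C)OO (terminal oxidant; the oxygen is passed on by catalytic SeO2, O=[Se]=O)
Why: Riley allylic oxidation (ene reaction, then [2,3]-sigmatropic shift) should oxidise the E-methyl of the trisubstituted alkene selectively to the (E)-allylic alcohol, while the vinyl group has no allylic hydrogen.

Step 3
Reactants: 3 (2E,6R)-2,6-dimethyl-6-[(triethylsilyl)oxy]octa-2,7-dien-1-ol
Product: 4 {[(3R,6E)-8-bromo-3,7-dimethylocta-1,6-dien-3-yl]oxy}triethylsilane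
Conditions: CBr4, PPh3, CH2Cl2, 0 °C
Reagents that add atoms: carbon tetrabromide, BrC(Br)(Br)Br
Why: Appel bromination turns the primary allylic alcohol into the bromide under neutral conditions without allylic transposition or loss of the silyl ether.

Step 4
Reactants: 4 {[(3R,6E)-8-bromo-3,7-dimethylocta-1,6-dien-3-yl]oxy}triethylsilane; 5 N-tert-butylethanimine
Product: 7 (4E,8R)-4,8-dimethyl-8-[(triethylsilyl)oxy]deca-4,9-dienal, via tert-butylimine 6 (not isolated)
Conditions: 5, LDA, THF, 0 °C; then 4, −78 to 0 °C; then AcOH/NaOAc buffer (pH 4.5), H2O, rt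
Reagents that add atoms: water, O
Why: Aza-enolate alkylation (metalated acetaldimine, SN2 at the primary allylic bromide) adds C6 and C5 in one operation, and buffered imine hydrolysis should free the γ,δ-unsaturated aldehyde without conjugation or desilylation.

Step 5
Reactants: 8 5-bromo-2-methylpent-2-ene
Product: 9 (2S)-2-(2-bromoethyl)-3,3-dimethyloxirane
Conditions: L-fructose-derived Shi ketone (30 mol%), Oxone, K2CO3, Bu4NHSO4 (cat.), MeCN/dimethoxymethane/aq. borate buffer, 0 °C
Reagents that add atoms: potassium peroxymonosulfate (Oxone), [K+].[O-]S(=O)(=O)OO (oxygen passed on by the ketone catalyst as its dioxirane)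
Why: Shi asymmetric epoxidation (chiral dioxirane, spiro transition state) of the trisubstituted alkene with the enantiomeric catalyst should give the (S)-epoxide, the centre that later fixes the absolute configuration of both rings.

Step 6
Reactants: 9 (2S)-2-(2-bromoethyl)-3,3-dimethyloxirane; 10 methyl 2-[bis(2,2,2-trifluoroethoxy)phosphoryl]acetate
Product: 11 methyl 2-[bis(2,2,2-trifluoroethoxy)phosphoryl]-4-[(2S)-3,3-dimethyloxiran-2-yl]butanoate (both epimers at C2)
Conditions: NaH, DMF, 0 °C; then 9, NaI (cat.), 50 °C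
Reagents that add atoms: none
Why: C-alkylation of the sodium phosphonoacetate by the primary bromide (SN2, iodide-assisted) joins C1 to the carbon that becomes C10; the new centre next to phosphorus is lost in step 7, so its configuration does not matter.

Step 7
Reactants: 7 (4E,8R)-4,8-dimethyl-8-[(triethylsilyl)oxy]deca-4,9-dienal; 11 methyl 2-[bis(2,2,2-trifluoroethoxy)phosphoryl]-4-[(2S)-3,3-dimethyloxiran-2-yl]butanoate
Product: 12 methyl (2Z,6E,10R)-2-{2-[(2S)-3,3-dimethyloxiran-2-yl]ethyl}-6,10-dimethyl-10-[(triethylsilyl)oxy]dodeca-2,6,11-trienoate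
Conditions: 11, KHMDS, 18-crown-6, THF, −78 °C; then 7
Reagents that add atoms: none
Why: Still–Gennari olefination (Z-selective Horner–Wadsworth–Emmons reaction of the trifluoroethyl phosphonate) should place the ester carbon C20 cis to C6, that is C1 trans to C6, the geometry that puts the C6 chain equatorial when ring A closes.

Step 8
Reactants: 12 methyl (2Z,6E,10R)-2-{2-[(2S)-3,3-dimethyloxiran-2-yl]ethyl}-6,10-dimethyl-10-[(triethylsilyl)oxy]dodeca-2,6,11-trienoate
Product: 13 (2Z,6E,10R)-2-{2-[(2S)-3,3-dimethyloxiran-2-yl]ethyl}-6,10-dimethyl-10-[(triethylsilyl)oxy]dodeca-2,6,11-trien-1-ol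
Conditions: DIBAL-H (2.5 equiv), CH2Cl2, −78 °C; Rochelle salt work-up
Reagents that add atoms: none
Why: DIBAL-H 1,2-reduction of the conjugated ester gives the allylic alcohol at low temperature, where the trisubstituted epoxide, the silyl ether and both alkene geometries should be retained.

Step 9
Reactants: 13 (2Z,6E,10R)-2-{2-[(2S)-3,3-dimethyloxiran-2-yl]ethyl}-6,10-dimethyl-10-[(triethylsilyl)oxy]dodeca-2,6,11-trien-1-ol
Product: 14 (2Z,6E,10R)-2-{2-[(2S)-3,3-dimethyloxiran-2-yl]ethyl}-6,10-dimethyl-10-[(triethylsilyl)oxy]dodeca-2,6,11-trien-1-yl acetate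
Conditions: Ac2O, pyridine, DMAP (cat.), CH2Cl2, 0 °C
Reagents that add atoms: acetic anhydride, CC(=O)OC(C)=O
Why: DMAP-catalysed acetylation of the only free hydroxyl installs the C20 acetate of the target before the rings exist, so C20 never has to be differentiated or oxidised on the decalin.

Step 10
Reactants: 14 (2Z,6E,10R)-2-{2-[(2S)-3,3-dimethyloxiran-2-yl]ethyl}-6,10-dimethyl-10-[(triethylsilyl)oxy]dodeca-2,6,11-trien-1-yl acetate
Product: 16 (13R)-20-acetoxy-13-[(triethylsilyl)oxy]labda-8(17),14-dien-3β-ol, via trimethylsilyl ether 15 (not isolated)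
Conditions: Cp2TiCl2 (20 mol%), Mn dust, TMSCl, 2,4,6-collidine, THF, rt; then aq. citric acid, THF
Reagents that add atoms: none
Why: Cp2TiCl (from Cp2TiCl2 and Mn) opens the epoxide homolytically at the tertiary C4–O bond; the C4 radical closes ring A by 6-endo-trig attack on C5, the tertiary C10 radical (β to the acetoxy group) closes ring B by a second 6-endo-trig attack on C9, and the tertiary C8 radical is captured by a second Cp2TiCl and loses a β-hydrogen from the C17 methyl to give the exocyclic alkene, while TMSCl/collidine turns the titanium over. The closest known reaction is the titanocene(III)-catalysed cascade cyclisation of epoxypolyprenes such as 10,11-epoxyfarnesyl acetate to the 3β-hydroxy bicyclic acetate with an exocyclic alkene. Both rings should close through chair-like transition states with the bulky C3–O–Ti group equatorial, so the (S)-epoxide centre controls C5 (H α, C6 equatorial because C1 is trans to C6 across C5=C10), C10 (new C10–C9 bond equatorial, CH2OAc axial and β, trans fusion) and C9 (side chain equatorial because C8=C9 is E). The step needs 6-endo rather than 5-exo closure, which the trisubstituted alkenes secure by giving tertiary radicals; it needs the tertiary radicals to cyclise faster than they are trapped, which their steric shielding and the low stationary Ti(III) concentration secure; and it needs termination toward C17, whose methyl hydrogens are the most accessible β-hydrogens. The allylic acetate, the silyl ether and the monosubstituted vinyl group should be inert to Cp2TiCl under these conditions.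

Step 11
Reactants: 16 (13R)-20-acetoxy-13-[(triethylsilyl)oxy]labda-8(17),14-dien-3β-ol
Product: 17 (13R)-20-acetoxy-13-[(triethylsilyl)oxy]labda-8(17),14-dien-3-one
Conditions: Dess–Martin periodinane, CH2Cl2, 0 °C to rt
Reagents that add atoms: none
Why: Dess–Martin oxidation of the only free alcohol gives the 3-ketone, which activates C2 and allows C3 to be reset later as the axial 3α-alcohol.

Step 12
Reactants: 17 (13R)-20-acetoxy-13-[(triethylsilyl)oxy]labda-8(17),14-dien-3-one
Product: 18 (13R)-20-acetoxy-13-[(triethylsilyl)oxy]-3-[(trimethylsilyl)oxy]labda-2,8(17),14-triene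
Conditions: TMSOTf, Et3N, CH2Cl2, 0 °C
Reagents that add atoms: trimethylsilyl trifluoromethanesulfonate, C[Si](C)(C)OS(=O)(=O)C(F)(F)F
Why: Soft enolisation to the silyl enol ether can only go toward C2 because C4 is quaternary, and it should leave the acetate alone, which a strong amide base might not.

Step 13
Reactants: 18 (13R)-20-acetoxy-13-[(triethylsilyl)oxy]-3-[(trimethylsilyl)oxy]labda-2,8(17),14-triene
Product: 21 (13R)-20-acetoxy-2α-hydroxy-13-[(triethylsilyl)oxy]labda-8(17),14-dien-3-one, via silyloxy epoxide 19 (not isolated), via 2α-silyloxy ketone 20 (not isolated)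
Conditions: DMDO (1.05 equiv), acetone/CH2Cl2, −78 to −40 °C; then aq. citric acid, THF, 0 °C
Reagents that add atoms: dimethyldioxirane, CC1(C)OO1
Why: Rubottom oxidation: the electron-rich enol ether should be epoxidised faster than the other alkenes and from the α-face, away from the axial C10–CH2OAc and 4β-methyl groups, giving the equatorial 2α-hydroxy ketone, which is also the more stable epimer.

Step 14
Reactants: 21 (13R)-20-acetoxy-2α-hydroxy-13-[(triethylsilyl)oxy]labda-8(17),14-dien-3-one
Product: 22 (13R)-20-acetoxy-13-[(triethylsilyl)oxy]labda-8(17),14-diene-2α,3α-diol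
Conditions: L-Selectride (2.2 equiv), THF, −78 °C; then AcOH
Reagents that add atoms: none
Why: Bulky trialkylborohydride reduction should deliver hydride along the equatorial path from the β-face, as is usual for 4,4-dimethyl-3-keto terpenoids, to give the axial 3α-alcohol and so the cis-2α,3α-diol; esters are not reduced at this temperature.

Step 15
Reactants: 22 (13R)-20-acetoxy-13-[(triethylsilyl)oxy]labda-8(17),14-diene-2α,3α-diol; 23 angelic acid [(Z)-2-methylbut-2-enoic acid]
Product: 25 (13R)-20-acetoxy-2α-(angeloyloxy)-13-[(triethylsilyl)oxy]labda-8(17),14-dien-3α-ol, via mixed anhydride 24 (not isolated)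
Conditions: 23, 2,4,6-trichlorobenzoyl chloride, Et3N, toluene, rt; then 22, toluene, 75 °C
Reagents that add atoms: none
Why: Yamaguchi-type esterification through the mixed trichlorobenzoic anhydride without DMAP should acylate the equatorial C2 hydroxyl in preference to the axial, neopentyl C3 hydroxyl and keep the Z geometry of the angeloyl group.

Step 16
Reactants: 25 (13R)-20-acetoxy-2α-(angeloyloxy)-13-[(triethylsilyl)oxy]labda-8(17),14-dien-3α-ol
Product: 26 (13R)-20-acetoxy-2α-(angeloyloxy)-13-[(triethylsilyl)oxy]labda-8(17),14-diene-3α,7α-diol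
Conditions: SeO2 (cat.), t-BuOOH, CH2Cl2, 0 °C to rt
Reagents that add atoms: tert-butyl hydroperoxide, CC(C)(C)OO (terminal oxidant; the oxygen is passed on by catalytic SeO2, O=[Se]=O)
Why: Riley allylic hydroxylation of the 1,1-disubstituted C8=C17 alkene (ene reaction removing the axial 7α-hydrogen, then [2,3]-shift returning oxygen to the same face) should give the axial 7α-alcohol with the exocyclic alkene restored; H-9 is tertiary and hindered, and the angelate and vinyl groups should not react.

Step 17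
Reactants: 26 (13R)-20-acetoxy-2α-(angeloyloxy)-13-[(triethylsilyl)oxy]labda-8(17),14-diene-3α,7α-diol
Product: 27 (13R)-20-acetoxy-2α-(angeloyloxy)labda-8(17),14-diene-3α,7α,13-triol (CNP0251485.1)
Conditions: HF·pyridine, pyridine, THF, 0 °C
Reagents that add atoms: none
Why: Fluoride cleavage of the tertiary triethylsilyl ether under pyridine-buffered conditions should leave the acetate, the angelate (no acyl migration) and the two allylic alcohols unchanged.

**Compound list**

1 | (R)-(−)-linalool, (3R)-3,7-dimethylocta-1,6-dien-3-ol | C=C[C@](C)(O)CCC=C(C)C | starting material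
2 | triethyl{[(3R)-3,7-dimethylocta-1,6-dien-3-yl]oxy}silane | C=C[C@](C)(O[Si](CC)(CC)CC)CCC=C(C)C | intermediate
3 | (2E,6R)-2,6-dimethyl-6-[(triethylsilyl)oxy]octa-2,7-dien-1-ol | C=C[C@](C)(O[Si](CC)(CC)CC)CC/C=C(\C)CO | intermediate
4 | {[(3R,6E)-8-bromo-3,7-dimethylocta-1,6-dien-3-yl]oxy}triethylsilane | C=C[C@](C)(O[Si](CC)(CC)CC)CC/C=C(\C)CBr | intermediate
5 | N-tert-butylethanimine (acetaldehyde N-tert-butylimine) | CC=NC(C)(C)C | starting material
6 | (4E,8R)-N-tert-butyl-4,8-dimethyl-8-[(triethylsilyl)oxy]deca-4,9-dien-1-imine | C=C[C@](C)(O[Si](CC)(CC)CC)CC/C=C(\C)CCC=NC(C)(C)C | intermediate (not isolated)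
7 | (4E,8R)-4,8-dimethyl-8-[(triethylsilyl)oxy]deca-4,9-dienal | C=C[C@](C)(O[Si](CC)(CC)CC)CC/C=C(\C)CCC=O | intermediate
8 | 5-bromo-2-methylpent-2-ene | CC(C)=CCCBr | starting material
9 | (2S)-2-(2-bromoethyl)-3,3-dimethyloxirane | CC1(C)O[C@H]1CCBr | intermediate
10 | methyl 2-[bis(2,2,2-trifluoroethoxy)phosphoryl]acetate | COC(=O)CP(=O)(OCC(F)(F)F)OCC(F)(F)F | starting material
11 | methyl 2-[bis(2,2,2-trifluoroethoxy)phosphoryl]-4-[(2S)-3,3-dimethyloxiran-2-yl]butanoate (both epimers at C2) | CC1(C)O[C@H]1CCC(C(=O)OC)P(=O)(OCC(F)(F)F)OCC(F)(F)F | intermediate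
12 | methyl (2Z,6E,10R)-2-{2-[(2S)-3,3-dimethyloxiran-2-yl]ethyl}-6,10-dimethyl-10-[(triethylsilyl)oxy]dodeca-2,6,11-trienoate | CC1(C)O[C@H]1CC/C(C(=O)OC)=C/CC/C(C)=C/CC[C@@](C)(O[Si](CC)(CC)CC)C=C | intermediate
13 | (2Z,6E,10R)-2-{2-[(2S)-3,3-dimethyloxiran-2-yl]ethyl}-6,10-dimethyl-10-[(triethylsilyl)oxy]dodeca-2,6,11-trien-1-ol | CC1(C)O[C@H]1CC/C(CO)=C/CC/C(C)=C/CC[C@@](C)(O[Si](CC)(CC)CC)C=C | intermediate
14 | (2Z,6E,10R)-2-{2-[(2S)-3,3-dimethyloxiran-2-yl]ethyl}-6,10-dimethyl-10-[(triethylsilyl)oxy]dodeca-2,6,11-trien-1-yl acetate | CC1(C)O[C@H]1CC/C(COC(C)=O)=C/CC/C(C)=C/CC[C@@](C)(O[Si](CC)(CC)CC)C=C | intermediate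
15 | (13R)-20-acetoxy-13-[(triethylsilyl)oxy]-3β-[(trimethylsilyl)oxy]labda-8(17),14-diene | C=C[C@](C)(O[Si](CC)(CC)CC)CC[C@H]1C(=C)CC[C@H]2C(C)(C)[C@@H](O[Si](C)(C)C)CC[C@]12COC(C)=O | intermediate (not isolated)
16 | (13R)-20-acetoxy-13-[(triethylsilyl)oxy]labda-8(17),14-dien-3β-ol | C=C[C@](C)(O[Si](CC)(CC)CC)CC[C@H]1C(=C)CC[C@H]2C(C)(C)[C@@H](O)CC[C@]12COC(C)=O | intermediate
17 | (13R)-20-acetoxy-13-[(triethylsilyl)oxy]labda-8(17),14-dien-3-one | C=C[C@](C)(O[Si](CC)(CC)CC)CC[C@H]1C(=C)CC[C@H]2C(C)(C)C(=O)CC[C@]12COC(C)=O | intermediate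
18 | (13R)-20-acetoxy-13-[(triethylsilyl)oxy]-3-[(trimethylsilyl)oxy]labda-2,8(17),14-triene | C=C[C@](C)(O[Si](CC)(CC)CC)CC[C@H]1C(=C)CC[C@H]2C(C)(C)C(O[Si](C)(C)C)=CC[C@]12COC(C)=O | intermediate
19 | (13R)-20-acetoxy-2α,3α-epoxy-13-[(triethylsilyl)oxy]-3β-[(trimethylsilyl)oxy]labda-8(17),14-diene | C=C[C@](C)(O[Si](CC)(CC)CC)CC[C@H]1C(=C)CC[C@H]2C(C)(C)[C@]3(O[Si](C)(C)C)O[C@@H]3C[C@]12COC(C)=O | intermediate (not isolated)
20 | (13R)-20-acetoxy-13-[(triethylsilyl)oxy]-2α-[(trimethylsilyl)oxy]labda-8(17),14-dien-3-one | C=C[C@](C)(O[Si](CC)(CC)CC)CC[C@H]1C(=C)CC[C@H]2C(C)(C)C(=O)[C@H](O[Si](C)(C)C)C[C@]12COC(C)=O | intermediate (not isolated)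
21 | (13R)-20-acetoxy-2α-hydroxy-13-[(triethylsilyl)oxy]labda-8(17),14-dien-3-one | C=C[C@](C)(O[Si](CC)(CC)CC)CC[C@H]1C(=C)CC[C@H]2C(C)(C)C(=O)[C@H](O)C[C@]12COC(C)=O | intermediate
22 | (13R)-20-acetoxy-13-[(triethylsilyl)oxy]labda-8(17),14-diene-2α,3α-diol | C=C[C@](C)(O[Si](CC)(CC)CC)CC[C@H]1C(=C)CC[C@H]2C(C)(C)[C@H](O)[C@H](O)C[C@]12COC(C)=O | intermediate
23 | angelic acid, (Z)-2-methylbut-2-enoic acid | C/C=C(/C)C(=O)O | starting material
24 | (Z)-2-methylbut-2-enoic 2,4,6-trichlorobenzoic anhydride | C/C=C(/C)C(=O)OC(=O)c1c(Cl)cc(Cl)cc1Cl | intermediate (not isolated)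
25 | (13R)-20-acetoxy-2α-(angeloyloxy)-13-[(triethylsilyl)oxy]labda-8(17),14-dien-3α-ol | C=C[C@](C)(O[Si](CC)(CC)CC)CC[C@H]1C(=C)CC[C@H]2C(C)(C)[C@H](O)[C@H](OC(=O)/C(C)=C\C)C[C@]12COC(C)=O | intermediate
26 | (13R)-20-acetoxy-2α-(angeloyloxy)-13-[(triethylsilyl)oxy]labda-8(17),14-diene-3α,7α-diol | C=C[C@](C)(O[Si](CC)(CC)CC)CC[C@H]1C(=C)[C@H](O)C[C@H]2C(C)(C)[C@H](O)[C@H](OC(=O)/C(C)=C\C)C[C@]12COC(C)=O | intermediate
27 | (13R)-20-acetoxy-2α-(angeloyloxy)labda-8(17),14-diene-3α,7α,13-triol | C=C[C@](C)(O)CC[C@H]1C(=C)[C@H](O)C[C@H]2C(C)(C)[C@H](O)[C@H](OC(=O)/C(C)=C\C)C[C@]12COC(C)=O | target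

**Count and risks**

Total step count: 17. Longest linear sequence: 15 steps (steps 1–4, then 7–17, from (R)-linalool).

Steps most likely to fail:

Step 10. The cascade may stop after ring A if the C10 radical is reduced or trapped by titanium (a C10–Ti species would lose acetate by β-elimination). The terminating β-hydride elimination may also give endocyclic alkenes alongside the exocyclic one, and diastereoselection may be modest. The fallback sets out from 12 and closes the two rings in separate radical events with C20 at the ester level. Titanocene(III)-catalysed reductive epoxide opening with collidinium chloride as proton source, followed by 6-endo Giese-type closure of the C4 radical onto the β-carbon (C5) of the enoate, should give methyl (13R)-3β-hydroxy-13-[(triethylsilyl)oxy]-9,10-secolabda-8,14-dien-20-oate F1. Its dianion (LDA, THF, −78 °C) would be oxidised with a copper(II) carboxylate, so that the α-ester radical closes ring B 6-endo onto C9 and the tertiary C8 radical is oxidised by copper(II) to the exocyclic alkene, giving methyl (13R)-3β-hydroxy-13-[(triethylsilyl)oxy]labda-8(17),14-dien-20-oate F2. Reduction with LiAlH4 would give (13R)-13-[(triethylsilyl)oxy]labda-8(17),14-diene-3β,20-diol F3, and acetylation of the primary hydroxyl (Ac2O, 2,4,6-collidine, −20 °C) would come back to the route at 16.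

Step 7. Z-selectivity may erode with the α-branched phosphonate, or the base-labile trifluoroethyl phosphonate may degrade before it meets the aldehyde. The fallback sets out from 7 and builds the trisubstituted alkene by alkyne hydrometalation and cross-coupling instead of olefination. Ohira–Bestmann homologation would give triethyl{[(3R,6E)-3,7-dimethylundeca-1,6-dien-10-yn-3-yl]oxy}silane F4. Lithiation and methyl chloroformate would give methyl (6E,10R)-6,10-dimethyl-10-[(triethylsilyl)oxy]dodeca-6,11-dien-2-ynoate F5. Palladium(0)-catalysed syn-hydrostannation with Bu3SnH should place tin at the α-carbon and hydrogen at C5, giving methyl (2E,6E,10R)-6,10-dimethyl-2-(tributylstannyl)-10-[(triethylsilyl)oxy]dodeca-2,6,11-trienoate F6. Iododestannylation with retention would give methyl (2E,6E,10R)-2-iodo-6,10-dimethyl-10-[(triethylsilyl)oxy]dodeca-2,6,11-trienoate F7. Negishi coupling with {2-[(2S)-3,3-dimethyloxiran-2-yl]ethyl}zinc bromide F8 (from 9, zinc dust and LiCl) would come back to the route at 12.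

Step 15. Acylation may occur at O3 or twice, and the activated angeloyl donor may isomerise from Z to E on heating. The fallback sets out from 22 and builds the Z alkene on the ester instead of transferring it. Carbodiimide coupling of the C2 hydroxyl with 2-[bis(2,2,2-trifluoroethoxy)phosphoryl]propanoic acid would give (13R)-20-acetoxy-2α-{2-[bis(2,2,2-trifluoroethoxy)phosphoryl]propanoyloxy}-13-[(triethylsilyl)oxy]labda-8(17),14-dien-3α-ol F9. Still–Gennari olefination with acetaldehyde (KHMDS, 18-crown-6, THF, −78 °C) should form the (Z)-2-methylbut-2-enoate and come back to the route at 25.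

**Further compounds**

F1 | step 10 | methyl (13R)-3β-hydroxy-13-[(triethylsilyl)oxy]-9,10-secolabda-8,14-dien-20-oate (both epimers at C10) | C=C[C@](C)(O[Si](CC)(CC)CC)CC/C=C(\C)CC[C@H]1C(C)(C)[C@@H](O)CCC1C(=O)OC
F2 | step 10 | methyl (13R)-3β-hydroxy-13-[(triethylsilyl)oxy]labda-8(17),14-dien-20-oate | C=C[C@](C)(O[Si](CC)(CC)CC)CC[C@H]1C(=C)CC[C@H]2C(C)(C)[C@@H](O)CC[C@]12C(=O)OC
F3 | step 10 | (13R)-13-[(triethylsilyl)oxy]labda-8(17),14-diene-3β,20-diol | C=C[C@](C)(O[Si](CC)(CC)CC)CC[C@H]1C(=C)CC[C@H]2C(C)(C)[C@@H](O)CC[C@]12CO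
F4 | step 7 | triethyl{[(3R,6E)-3,7-dimethylundeca-1,6-dien-10-yn-3-yl]oxy}silane | C=C[C@](C)(O[Si](CC)(CC)CC)CC/C=C(\C)CCC#C
F5 | step 7 | methyl (6E,10R)-6,10-dimethyl-10-[(triethylsilyl)oxy]dodeca-6,11-dien-2-ynoate | C=C[C@](C)(O[Si](CC)(CC)CC)CC/C=C(\C)CCC#CC(=O)OC
F6 | step 7 | methyl (2E,6E,10R)-6,10-dimethyl-2-(tributylstannyl)-10-[(triethylsilyl)oxy]dodeca-2,6,11-trienoate | C=C[C@](C)(O[Si](CC)(CC)CC)CC/C=C(\C)CC/C=C(/[Sn](CCCC)(CCCC)CCCC)C(=O)OC
F7 | step 7 | methyl (2E,6E,10R)-2-iodo-6,10-dimethyl-10-[(triethylsilyl)oxy]dodeca-2,6,11-trienoate | C=C[C@](C)(O[Si](CC)(CC)CC)CC/C=C(\C)CC/C=C(/I)C(=O)OC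
F8 | step 7 | {2-[(2S)-3,3-dimethyloxiran-2-yl]ethyl}zinc bromide | CC1(C)O[C@H]1CC[Zn]Br
F9 | step 15 | (13R)-20-acetoxy-2α-{2-[bis(2,2,2-trifluoroethoxy)phosphoryl]propanoyloxy}-13-[(triethylsilyl)oxy]labda-8(17),14-dien-3α-ol | C=C[C@](C)(O[Si](CC)(CC)CC)CC[C@H]1C(=C)CC[C@H]2C(C)(C)[C@H](O)[C@H](OC(=O)C(C)P(=O)(OCC(F)(F)F)OCC(F)(F)F)C[C@]12COC(C)=O
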